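The numbers of this flask are those of an exercise, and the outcome is calculated.

First end groups have two exits here, rings and links, so ask how they divide. Read the flasks, the steps and the questions:

| flask | first end groups | second end groups | time | remark |
|---|---|---|---|---|
| midnight | 47 mM (fed, over 30 s) | 51.7 mM | 3.0 min | all else is in the flask from the start; the feed brings no volume worth counting |
| noon | 47 mM (in portions, 2, over 2.0 min) | 51.7 mM | 3.0 min | first portion at the start, last at 2.0 min |
| autumn | 47 mM | 51.7 mM | 3.0 min | everything together at the start |
| dawn | 47 mM (fed, over 2.0 min) | 51.7 mM | 3.0 min | all else is in the flask from the start; the feed brings no volume worth counting |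
| winter | 47 mM | 51.7 mM (fed, over 2.0 min) | 3.0 min | all else is in the flask from the start; the feed brings no volume worth counting |

    first end groups + second end groups → links (k1 = 0.72 M⁻¹ s⁻¹)
    first end groups + second end groups → rings, rate k2*[first end groups] as long as [second end groups] is above zero (k2 = 0.076 s⁻¹)
    second end groups + links ⇌ idle adduct, settled at all times (K3 = 100 M⁻¹)
    links ⇌ isomer of the product (K4 = 1.0, k4 = 0.0020 s⁻¹)
    second end groups + links → over-reaction product (k5 = 0.15 M⁻¹ s⁻¹)

- the flask that comes out highest in amount of rings, in percent of the first end groups charged; "all alike" if 1.5 percentage points covers them all (midnight / noon / autumn / dawn / winter / all alike)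
- amount of rings at the end, in percent of the first end groups charged, midnight
- amount of rings at the end, in percent of the first end groups charged, noon
- amount of rings at the end, in percent of the first end groups charged, autumn
- amount of rings at the end, in percent of the first end groups charged, dawn
- amount of rings at the end, in percent of the first end groups charged, winter

- links is meant together with its idle adduct
- run time (midnight): 3.0 min

Compare the exits. Each uses one first end group and one second end group, but the ring step ignores [second end groups] while that stays above zero, and the link step grows with it. Write [B] for free second end groups. Name the [B] at which both exits run equally the crossover concentration, a selectivity factor written as a concentration: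

crossover = 0.076 s⁻¹ / 0.72 M⁻¹ s⁻¹ = 106 mM

A first end group reacting at [B] becomes a ring with the share crossover / (crossover + [B]).

Now run autumn in slow motion. At the first instant [B] is 51.7 mM, about half the crossover, so the ring share is 67.1 %. Halfway through the first end groups, [B] is 28.2 mM and the share 78.9 %. At the end, with first end groups as limiting reagent, their charge being smaller than that of second end groups, [B] by subtraction is 4.70 mM and the share 95.7 %. Sum the shares over the charge:

rings = crossover × ln((crossover + [B] at start) / (crossover + [B] at end)) = 37.5 mM, or 79.7 % of the charge

The idle adduct holds second end groups away, with a balance term of 5.2 at the start, greater than one, so I take this figure as low.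

Feeding first end groups leaves this sum alone, since [B] follows how many have reacted, not when. Midnight, noon and dawn therefore get my figure too, provided they finish: the ring lifetime is 13.2 s, shorter than the 60.0 s that remain after the last addition.

Winter reverses the picture. The feed brings 0.431 mM s⁻¹, less than the 3.57 mM s⁻¹ the ring step can take at the start, so [B] stays close to zero and the share close to one. That lasts until [first end groups] falls to 5.67 mM. The last 12.1 % of the charge meets a [B] no longer close to zero; I give that stretch, as a round estimate, the share 95.7 % and commit to 99.5 %.

The forecast names winter, with 78.5 % for midnight, 78.5 % for noon, 78.5 % for autumn, 78.3 % for dawn and 99.5 % for winter, holding that under first-end-group feeding “the ring/link split barely changes”. My autumn figure of 79.7 % stands higher than its number.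

The simulation gives 81.8 % for midnight, 81.5 % for noon, 81.8 % for autumn, 81.8 % for dawn and 99.8 % for winter, so winter comes out highest, and the forecast holds on each mark.

Ask what ten times the time would change. Noon at 3.00 min still holds 0.40 % of its first end groups beside [B] of 2.60 mM. The crossover gives these a ring share of 97.6 %, worth 0.39 percentage points, which brings noon to 81.9 %, and noon reads 81.9 % at 30.0 min. Its links meanwhile go from 14.5 % to 6.64 %. Winter keeps 0.016 % of its first end groups at [B] of 4.67 mM, a share of 95.8 %, worth 0.016 points, and its rings read 99.8 % at 30.0 min.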